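**Plan**

1. Retrosynthesis: first the two ring B C–Br bonds (ortho and para to the phenol OH) are cut; then the ring A C–OMe bond is cut and that carbon is joined to the phenol oxygen, giving a dibenzo-1,4-dioxin; last, both ring A C–O bonds are cut to tetrabromobenzyne and 1,2-benzoquinone.
2. Enabling feature: ring A has two neighbouring oxygens (C1–OMe, C6–OAr) beside four bromines on C2 to C5, the pattern left when a symmetric tetrabromobenzyne takes up two oxygens, and ring B is a 1,2-dioxygenated benzene, the reduced form of an o-quinone.
3. Forward: tetrabromophthalic anhydride is taken to tetrabromoanthranilic acid (aryne source) and catechol to 1,2-benzoquinone; their cycloaddition closes the central 1,4-dioxin ring, the only ring made in the route.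
4. Methoxide then opens the dioxin at ring A, and the phenol set free directs two bromines into ring B in the last step.
5. Ring B stays free of bromine up to the dioxin so that the two ether oxygens are equivalent and the opening can lead to one phenol only.
6. Stereochemistry: the target has no stereocentre and no stereogenic double bond, so none has to be set.

Key step: step 4

Assumption: 1,2-benzoquinone is labile; it is taken to last as a cold, dry, ether-free solution for the short time between its preparation and the cycloaddition and is never stored.

**Route**

Step 1
Reactants: 1 tetrabromophthalic anhydride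
Product: 2 tetrabromophthalimide
Conditions: NH4OAc, AcOH, reflux
Reagents that add atoms: ammonium acetate, CC(=O)[O-].[NH4+]
Why: Aminolysis of the anhydride by ammonia from NH4OAc followed by cyclodehydration in hot acetic acid is the standard imide synthesis from a phthalic anhydride.

Step 2
Reactants: 2 tetrabromophthalimide
Product: 4 2-amino-3,4,5,6-tetrabromobenzoic acid, via tetrabromophthalamic acid 3 (not isolated)
Conditions: aq. NaOH, 0 °C; aq. NaOCl, 0 → 80 °C; then HCl to pH 2
Reagents that add atoms: sodium hydroxide, [Na+].[OH-]
Why: Hydroxide opens the imide to the amide acid 3 and the Hofmann rearrangement then moves the aryl group from the amide carbon to nitrogen with loss of that carbon as carbonate, the classical way from a phthalimide to an anthranilic acid.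

Step 3
Reactants: 5 catechol
Product: 6 1,2-benzoquinone
Conditions: Ag2O, Na2SO4, dry Et2O, 0 °C; filtered cold, solvent exchanged for CH2Cl2 below 0 °C, used at once
Reagents that add atoms: none
Why: Ag2O is a mild two-electron oxidant for the oxidation of catechols to o-quinones, and the cold, anhydrous, acid-free conditions are chosen because the unsubstituted quinone dimerises and hydrates easily.

Step 4
Reactants: 4 2-amino-3,4,5,6-tetrabromobenzoic acid; 6 1,2-benzoquinone
Product: 9 1,2,3,4-tetrabromodibenzo[b,e][1,4]dioxine, via tetrabromobenzenediazonium-2-carboxylate 7 (not isolated), via tetrabromobenzyne 8 (not isolated)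
Conditions: isoamyl nitrite, CH2Cl2/MeCN, 40 °C; 4 in MeCN added slowly to excess 6 and the nitrite; no ether solvent
Reagents that add atoms: none
Why: Aprotic diazotization of 4 gives the zwitterion 7, which loses N2 and CO2 at 40 °C to release the aryne 8, whose strained triple bond is made strongly electrophilic by four bromines. The quinone 6 serves as a 4π heterodiene through its O=C–C=O unit and the aryne as the 2π partner, so that both aryl C–O bonds form in one hetero-Diels–Alder reaction. The closest known reaction type is the [4+2] addition of arynes across the two oxygens of o-quinones to give dibenzo-1,4-dioxins. The central six-membered 1,4-dioxin ring is the only ring closed, by cycloaddition of the two partners, and no stereocentre is created. The step needs addition across the two oxygens and not across the carbon diene (C3 and C6 of 6) or a single C=C or C=O bond; the electron-poor aryne should prefer the oxygen lone pairs over the electron-poor carbon diene, and only the O,O-adduct turns ring B into a benzene ring. Both partners are symmetric, so no question of orientation arises.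

Step 5
Reactants: 9 1,2,3,4-tetrabromodibenzo[b,e][1,4]dioxine
Product: 10 2-(2,3,4,5-tetrabromo-6-methoxyphenoxy)phenol
Conditions: NaOMe (1.2 equiv), DMF/MeOH, 25 → 60 °C; then aq. HCl
Reagents that add atoms: sodium methoxide, C[O-].[Na+]
Why: Proposed new method: methoxide should add at one of the two equivalent oxygen-bearing carbons of ring A, whose four bromines let the ring carry the negative charge, and the adduct should expel the 2-aryloxyphenoxide, a far weaker base than methoxide, so that the opening is downhill, stops after one cleavage because the product is an anion, and gives the same phenol from either ether bond since ring B is unsubstituted; the closest known reaction type is alkoxide SNAr cleavage of perhalogenated diaryl ethers.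

Step 6
Reactants: 10 2-(2,3,4,5-tetrabromo-6-methoxyphenoxy)phenol
Product: 11 2,4-dibromo-6-(2,3,4,5-tetrabromo-6-methoxyphenoxy)phenol
Conditions: Br2 (2.1 equiv), AcOH, 15–25 °C
Reagents that add atoms: bromine, BrBr
Why: Electrophilic aromatic bromination is directed by the free OH to its one open ortho position and its para position, the ether oxygen bound to the electron-poor ring A being a much weaker director and ring A having no free position, so two equivalents of Br2 should give the target pattern.

**Compound list**

1 | tetrabromophthalic anhydride (4,5,6,7-tetrabromo-2-benzofuran-1,3-dione) | O=C1OC(=O)c2c(Br)c(Br)c(Br)c(Br)c12 | starting material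
2 | tetrabromophthalimide (4,5,6,7-tetrabromoisoindoline-1,3-dione) | O=C1NC(=O)c2c(Br)c(Br)c(Br)c(Br)c12 | intermediate
3 | tetrabromophthalamic acid (2-carbamoyl-3,4,5,6-tetrabromobenzoic acid, present as its sodium salt) | NC(=O)c1c(Br)c(Br)c(Br)c(Br)c1C(=O)O | intermediate
4 | 2-amino-3,4,5,6-tetrabromobenzoic acid (tetrabromoanthranilic acid) | Nc1c(Br)c(Br)c(Br)c(Br)c1C(=O)O | intermediate
5 | catechol (benzene-1,2-diol) | Oc1ccccc1O | starting material
6 | 1,2-benzoquinone (cyclohexa-3,5-diene-1,2-dione) | O=C1C=CC=CC1=O | intermediate
7 | 3,4,5,6-tetrabromobenzenediazonium-2-carboxylate | N#[N+]c1c(Br)c(Br)c(Br)c(Br)c1C(=O)[O-] | intermediate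
8 | tetrabromobenzyne (3,4,5,6-tetrabromo-1,2-didehydrobenzene) | BrC1=C(Br)C(Br)=C(Br)C#C1 | intermediate
9 | 1,2,3,4-tetrabromodibenzo[b,e][1,4]dioxine | Brc1c(Br)c(Br)c(Br)c2Oc3ccccc3Oc12 | intermediate
10 | 2-(2,3,4,5-tetrabromo-6-methoxyphenoxy)phenol | COc1c(Br)c(Br)c(Br)c(Br)c1Oc1ccccc1O | intermediate
11 | 2,4-dibromo-6-(2,3,4,5-tetrabromo-6-methoxyphenoxy)phenol | COc1c(Br)c(Br)c(Br)c(Br)c1Oc1cc(Br)cc(Br)c1O | target

**Summary**

Total step count: 6. Longest linear sequence: 5 steps (steps 1, 2, 4, 5, 6); step 3 is the side branch.

**Steps most likely to fail**

Step 5 (new method). Methoxide may replace a ring A bromine by SNAr, or abstract bromine, faster than it adds at the oxygen-bearing carbons. The phenoxide formed may also close again onto the neighbouring C–Br of ring A with loss of bromide. The fallback uses known reaction types only, sets out from 5 and comes back at 10. Catechol 5 is brominated exhaustively (Br2, AcOH) to tetrabromocatechol F1. One of its two equivalent hydroxyls is methylated (MeI, one equivalent, K2CO3, DMF) to 2,3,4,5-tetrabromo-6-methoxyphenol F2. Its phenoxide displaces fluoride from 2-fluorobenzaldehyde (K2CO3, DMAc, 130 °C, SNAr) to give 2-(2,3,4,5-tetrabromo-6-methoxyphenoxy)benzaldehyde F3. Baeyer–Villiger oxidation with mCPBA in CH2Cl2 gives 2-(2,3,4,5-tetrabromo-6-methoxyphenoxy)phenyl formate F4, and hydrolysis (KOH, MeOH/H2O) gives 10, from which step 6 runs as planned.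

Step 4 (key step). The aryne may add across the carbon diene of the quinone, a mode known for unhalogenated o-quinones with simple arynes, or across one C=O or C=C bond. It may also be consumed by the alcohol and water that the diazotization sets free. The fallback swaps the roles of the partners, sets out from 5 and comes back at 9. Tetrabromocatechol F1, made from 5 as in the fallback to step 5, is oxidized (HNO3, AcOH) to 3,4,5,6-tetrabromo-1,2-benzoquinone F5, a stable perhalogenated quinone of the kind known to take up arynes at its two oxygens. Anthranilic acid and isoamyl nitrite in refluxing ClCH2CH2Cl give benzenediazonium-2-carboxylate F6 and from it benzyne F7, which adds across the two oxygens of F5 to give 9. In this variant the ring B C–O bonds are formed instead of the ring A ones.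

Step 3. The unsubstituted quinone may dimerise, hydrate or polymerise during filtration and solvent exchange, so that too little intact heterodiene reaches step 4. The fallback needs neither quinone nor aryne, sets out from 5 and comes back at 9. Catechol 5 is heated with hexabromobenzene and K2CO3 in NMP at 130–150 °C. A first SNAr gives 2-(pentabromophenoxy)phenol F8, whose phenoxide closes onto the neighbouring C–Br in a second SNAr to give 9. This double condensation is the known type of route to tetrahalodibenzodioxins from catechol and hexahalobenzenes.

**Further compounds**

F1 | step 5 | tetrabromocatechol (3,4,5,6-tetrabromobenzene-1,2-diol) | Oc1c(O)c(Br)c(Br)c(Br)c1Br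
F2 | step 5 | 2,3,4,5-tetrabromo-6-methoxyphenol | COc1c(O)c(Br)c(Br)c(Br)c1Br
F3 | step 5 | 2-(2,3,4,5-tetrabromo-6-methoxyphenoxy)benzaldehyde | COc1c(Br)c(Br)c(Br)c(Br)c1Oc1ccccc1C=O
F4 | step 5 | 2-(2,3,4,5-tetrabromo-6-methoxyphenoxy)phenyl formate | COc1c(Br)c(Br)c(Br)c(Br)c1Oc1ccccc1OC=O
F5 | step 4 | 3,4,5,6-tetrabromo-1,2-benzoquinone | O=C1C(=O)C(Br)=C(Br)C(Br)=C1Br
F6 | step 4 | benzenediazonium-2-carboxylate | N#[N+]c1ccccc1C(=O)[O-]
F7 | step 4 | benzyne | C1#CC=CC=C1
F8 | step 3 | 2-(pentabromophenoxy)phenol | Oc1ccccc1Oc1c(Br)c(Br)c(Br)c(Br)c1Br
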